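Ring numbering: the eleven-membered carbocycle is C1 (quaternary; methyl and 4-methylpent-3-enyl), C2=C3 (E), C4 (acyloxy carbinol), C5–C6 (fused oxirane ring, methyl on C5), C7, C8, C9 (hydroxymethyl)=C10, C11.
Enabling feature: the oxygen-bearing C4 has the E alkene C2=C3 on one side and the oxirane carbon C5 on the other. The ring bond C3–C4 therefore maps onto the addition of a C3 alkenyl metal to a formyl group carried by the oxirane.
Cuts, in order: the C4 ester and the C9 silyl ether; ring bond C3–C4; the oxirane back to a Z C5=C6 allylic alcohol; C5=C6 and C9=C10 by olefination; C10–C11 by one-carbon homologation; C2=C3 by iodo-olefination; C1 back to geraniol.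
Forward: the chain grows from C1 outwards (C2=C3–I, then C11–C10, then C9 with C8–C6, then C5–C4). The oxirane is made on the open chain, and the eleven-membered ring is closed last, before acylation and desilylation.
Stereochemistry: C1 comes from Sharpless epoxidation of geraniol followed by a stereospecific 1,2-shift. C5 and C6 come from a second Sharpless epoxidation, and C4 is set on ring closure under control of C5. Alkene geometries come from the Takai (E C2=C3), stabilised-ylide Wittig (C8 cis to C11) and Still–Gennari (Z C5=C6) olefinations.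

Key step: step 19

Assumption: ethyl 2-[bis(2,2,2-trifluoroethoxy)phosphoryl]propanoate is taken as a purchasable reagent, and the locants C1–C11 defined above are also used for the open-chain compounds.

Step 1
Reactants: 1 geraniol
Product: 2 (2S,3S)-2,3-epoxygeraniol
Conditions: Ti(OiPr)4 (5 mol %), L-(+)-diethyl tartrate (7 mol %), tBuOOH, 4 Å molecular sieves, CH2Cl2, −20 °C
Reagents that add atoms: tert-butyl hydroperoxide, CC(C)(C)OO
Why: Sharpless asymmetric epoxidation reacts only at the alkene of the allylic alcohol, and the L-(+)-tartrate catalyst delivers oxygen to the face that gives the 2S,3S oxirane, from which the C1 configuration is later derived.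

Step 2
Reactants: 2 (2S,3S)-2,3-epoxygeraniol
Product: 3 (2S,3S)-2,3-epoxygeranyl tert-butyldimethylsilyl ether
Conditions: tBuMe2SiCl, imidazole, DMF, 0 °C to rt
Reagents that add atoms: tert-butyldimethylsilyl chloride, CC(C)(C)[Si](C)(C)Cl
Why: Imidazole-promoted silylation of the primary alcohol touches no stereocentre and installs the siloxymethyl group that has to migrate in the next step.

Step 3
Reactants: 3 (2S,3S)-2,3-epoxygeranyl tert-butyldimethylsilyl ether
Product: 4 (2S)-2-{[(tert-butyldimethylsilyl)oxy]methyl}-2,6-dimethylhept-5-enal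
Conditions: MeAl(OAr)2 (Ar = 4-bromo-2,6-di-tert-butylphenyl, 20 mol %), CH2Cl2, −78 to −40 °C
Reagents that add atoms: none
Why: In this Lewis-acid-promoted rearrangement of an epoxy silyl ether to a β-siloxy aldehyde (semipinacol type), the bulky aluminium phenoxide opens the tertiary C–O bond while the siloxymethyl carbon shifts to its rear side, so the oxirane configuration passes with inversion to the new quaternary carbon C1 (formyl carbon = C2, CH2OSi carbon = C11).

Step 4
Reactants: 4 (2S)-2-{[(tert-butyldimethylsilyl)oxy]methyl}-2,6-dimethylhept-5-enal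
Product: 5 tert-butyl({(2R)-2-[(E)-2-iodoethenyl]-2,6-dimethylhept-5-en-1-yl}oxy)dimethylsilane
Conditions: CrCl2 (6 equiv), CHI3 (2 equiv), THF, 0 °C to rt
Reagents that add atoms: iodoform, IC(I)I
Why: In the Takai iodo-olefination the geminal dichromium reagent from CHI3 adds to the non-enolisable aldehyde and eliminates to the E iodoalkene, a preference reinforced by the bulky quaternary neighbour; C1 keeps its arrangement and the descriptor changes by priority only.

Step 5
Reactants: 5 tert-butyl({(2R)-2-[(E)-2-iodoethenyl]-2,6-dimethylhept-5-en-1-yl}oxy)dimethylsilane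
Product: 6 (2R)-2-[(E)-2-iodoethenyl]-2,6-dimethylhept-5-en-1-ol
Conditions: Bu4NF, THF, 0 °C to rt
Reagents that add atoms: none
Why: Fluoride cleaves the only Si–O bond present, and the E iodoalkene resists elimination because its vicinal hydrogen is cis to iodine.

Step 6
Reactants: 6 (2R)-2-[(E)-2-iodoethenyl]-2,6-dimethylhept-5-en-1-ol
Product: 7 (2R)-2-[(E)-2-iodoethenyl]-2,6-dimethylhept-5-enal
Conditions: Dess–Martin periodinane, CH2Cl2, 0 °C to rt
Reagents that add atoms: none
Why: Dess–Martin oxidation stops at the aldehyde under nearly neutral conditions, and the product can neither epimerise nor move its alkene into conjugation because the α-carbon is quaternary.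

Step 7
Reactants: 7 (2R)-2-[(E)-2-iodoethenyl]-2,6-dimethylhept-5-enal
Product: 8 (1E,3S)-1-iodo-3-(2-methoxyethenyl)-3,7-dimethylocta-1,6-diene
Conditions: Ph3PCH2OMe Cl (1.6 equiv), KN(SiMe3)2 (1.5 equiv), THF, 0 °C; then 7, 0 °C to rt
Reagents that add atoms: (methoxymethyl)triphenylphosphonium chloride, COC[P+](c1ccccc1)(c1ccccc1)c1ccccc1.[Cl-]
Why: The small methoxymethylene ylide undergoes the Wittig reaction even with α-quaternary aldehydes and brings in C10, and the mixed enol ether geometry does not matter because it is lost on hydrolysis.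

Step 8
Reactants: 8 (1E,3S)-1-iodo-3-(2-methoxyethenyl)-3,7-dimethylocta-1,6-diene
Product: 9 (3S)-3-[(E)-2-iodoethenyl]-3,7-dimethyloct-6-enal
Conditions: 1 M HCl, THF, 0 °C to rt
Reagents that add atoms: water, O
Why: Dilute aqueous acid protonates the electron-rich enol ether much faster than the trisubstituted alkene, and hydrolysis of the oxocarbenium ion completes the one-carbon homologation to C11H2–C10HO.

Step 9
Reactants: 10 ethyl (triphenyl-λ5-phosphanylidene)acetate; 11 allyl bromide
Product: 13 ethyl 2-(triphenyl-λ5-phosphanylidene)pent-4-enoate, via phosphonium bromide 12 (not isolated)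
Conditions: CHCl3, reflux; then 1 M NaOH, CH2Cl2/H2O, rt
Reagents that add atoms: none
Why: C-alkylation of the stabilised ylide by the reactive allylic bromide gives the phosphonium salt, which hydroxide deprotonates to the α-allyl ylide, whose allyl group supplies C8, C7 and C6 with the terminal alkene as a latent C6 aldehyde.

Step 10
Reactants: 9 (3S)-3-[(E)-2-iodoethenyl]-3,7-dimethyloct-6-enal; 13 ethyl 2-(triphenyl-λ5-phosphanylidene)pent-4-enoate
Product: 14 ethyl (2E,5S)-5-[(E)-2-iodoethenyl]-5,9-dimethyl-2-(prop-2-en-1-yl)deca-2,8-dienoate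
Conditions: toluene, 90 °C
Reagents that add atoms: none
Why: Wittig olefination with an α-substituted stabilised ylide places the ester trans to the aldehyde chain, which gives the E enoate with C8 cis to C11 as the ring requires, under neutral conditions that spare the iodoalkene.

Step 11
Reactants: 14 ethyl (2E,5S)-5-[(E)-2-iodoethenyl]-5,9-dimethyl-2-(prop-2-en-1-yl)deca-2,8-dienoate
Product: 15 (2E,5S)-5-[(E)-2-iodoethenyl]-5,9-dimethyl-2-(prop-2-en-1-yl)deca-2,8-dien-1-ol
Conditions: iBu2AlH (2.5 equiv), CH2Cl2, −78 °C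
Reagents that add atoms: none
Why: iBu2AlH reduces the conjugated ester by twofold 1,2-hydride delivery to the allylic alcohol at low temperature and leaves the iodoalkene and the isolated alkenes alone.

Step 12
Reactants: 15 (2E,5S)-5-[(E)-2-iodoethenyl]-5,9-dimethyl-2-(prop-2-en-1-yl)deca-2,8-dien-1-ol
Product: 16 tert-butyldimethylsilyl ether of 15
Conditions: tBuMe2SiCl, imidazole, CH2Cl2, rt
Reagents that add atoms: tert-butyldimethylsilyl chloride, CC(C)(C)[Si](C)(C)Cl
Why: Silylation masks the C9 hydroxymethyl group so that later only the C4 allylic alcohol can direct the titanium epoxidation, and this ether should last to the final step and leave under mild fluoride.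

Step 13
Reactants: 16 tert-butyldimethylsilyl ether of 15
Product: 18 (4E,7S)-4-{[(tert-butyldimethylsilyl)oxy]methyl}-7-[(E)-2-iodoethenyl]-7,11-dimethyldodeca-4,10-dien-1-ol, via B-alkyl-9-borabicyclononane 17 (not isolated)
Conditions: 9-borabicyclo[3.3.1]nonane (1.2 equiv), THF, 0 °C to rt; then NaOH, H2O2, 0 °C
Reagents that add atoms: hydrogen peroxide, OO; 9-borabicyclo[3.3.1]nonane, B1C2CCCC1CCC2 (boron stays only in 17)
Why: Brown hydroboration with the bulky dialkylborane selects the monosubstituted terminal alkene over the two trisubstituted alkenes and the hindered, deactivated iodoalkene and puts boron on C6, and alkaline peroxide then gives the primary alcohol.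

Step 14
Reactants: 18 (4E,7S)-4-{[(tert-butyldimethylsilyl)oxy]methyl}-7-[(E)-2-iodoethenyl]-7,11-dimethyldodeca-4,10-dien-1-ol
Product: 19 (4E,7S)-4-{[(tert-butyldimethylsilyl)oxy]methyl}-7-[(E)-2-iodoethenyl]-7,11-dimethyldodeca-4,10-dienal
Conditions: Dess–Martin periodinane, CH2Cl2, 0 °C to rt
Reagents that add atoms: none
Why: Dess–Martin oxidation converts the only free alcohol into the C6 aldehyde without affecting the silyl ether, the alkenes or the iodoalkene.

Step 15
Reactants: 19 (4E,7S)-4-{[(tert-butyldimethylsilyl)oxy]methyl}-7-[(E)-2-iodoethenyl]-7,11-dimethyldodeca-4,10-dienal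
Product: 20 ethyl (2Z,6E,9S)-6-{[(tert-butyldimethylsilyl)oxy]methyl}-9-[(E)-2-iodoethenyl]-2,9,13-trimethyltetradeca-2,6,12-trienoate
Conditions: ethyl 2-[bis(2,2,2-trifluoroethoxy)phosphoryl]propanoate, KN(SiMe3)2, 18-crown-6, THF, −78 °C
Reagents that add atoms: ethyl 2-[bis(2,2,2-trifluoroethoxy)phosphoryl]propanoate, CCOC(=O)C(C)P(=O)(OCC(F)(F)F)OCC(F)(F)F
Why: In the Still–Gennari olefination the electron-poor phosphonate with a dissociated potassium counter-ion eliminates irreversibly from the kinetic adduct and gives the Z enoate (ester cis to C7), the geometry that later becomes the cis relation of C4 and C7 on the oxirane.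

Step 16
Reactants: 20 ethyl (2Z,6E,9S)-6-{[(tert-butyldimethylsilyl)oxy]methyl}-9-[(E)-2-iodoethenyl]-2,9,13-trimethyltetradeca-2,6,12-trienoate
Product: 21 (2Z,6E,9S)-6-{[(tert-butyldimethylsilyl)oxy]methyl}-9-[(E)-2-iodoethenyl]-2,9,13-trimethyltetradeca-2,6,12-trien-1-ol
Conditions: iBu2AlH (2.5 equiv), CH2Cl2, −78 °C
Reagents that add atoms: none
Why: Low-temperature 1,2-reduction of the enoate with iBu2AlH gives the Z allylic alcohol with retention of the alkene geometry.

Step 17
Reactants: 21 (2Z,6E,9S)-6-{[(tert-butyldimethylsilyl)oxy]methyl}-9-[(E)-2-iodoethenyl]-2,9,13-trimethyltetradeca-2,6,12-trien-1-ol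
Product: 22 (2S,3R)-epoxy alcohol (oxirane at C5–C6, C4 as CH2OH)
Conditions: Ti(OiPr)4 (20 mol %), L-(+)-diethyl tartrate (24 mol %), tBuOOH, 4 Å molecular sieves, CH2Cl2, −20 °C
Reagents that add atoms: tert-butyl hydroperoxide, CC(C)(C)OO
Why: Sharpless asymmetric epoxidation is directed by the only free allylic alcohol, its syn oxygen transfer keeps C4 and C7 cis, and the L-(+)-tartrate catalyst selects the face that gives the 2S,3R epoxy alcohol (C5 and C6 as in the target) under reagent control, independent of the remote C1.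

Step 18
Reactants: 22 (2S,3R)-epoxy alcohol
Product: 23 seco iodo epoxy aldehyde (2R,3R at the oxirane)
Conditions: nPr4N[RuO4] (5 mol %), N-methylmorpholine N-oxide, 4 Å molecular sieves, CH2Cl2, rt
Reagents that add atoms: none
Why: Ley–Griffith oxidation works under neutral anhydrous conditions that leave the oxirane, silyl ether and iodoalkene intact, and the aldehyde has no α-hydrogen to lose; the C5 descriptor changes from S to R by priority only.

Step 19
Reactants: 23 seco iodo epoxy aldehyde
Product: 26 macrocyclic epoxy alcohol (4S), via alkenylchromium dichloride 24 (not isolated), via chromium alkoxide 25 (not isolated)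
Conditions: CrCl2 (10 equiv), NiCl2 (0.1 equiv), degassed DMSO, 23 added by syringe pump (final 2 mM), rt; H2O work-up
Reagents that add atoms: none
Why: Divalent chromium reduces NiCl2 to zerovalent nickel; oxidative addition of the C3–I bond and transmetalation then give the alkenylchromium dichloride 24 (trivalent chromium) with the E geometry intact, and its carbonyl addition gives the alkoxide 25, which water releases as 26. The closest known reaction type is the Nozaki–Hiyama–Kishi macrocyclisation of ω-iodoalkenyl aldehydes, a family that also includes organochromium ring closures onto α,β-epoxy aldehydes. The eleven-membered carbocycle forms in an 11-exo-trig mode (C3 onto the formyl carbon, carbonyl oxygen outside the ring), while the oxirane ring is only a spectator. C4 is governed by C5: no chelate is expected in the strongly coordinating solvent, so C3 should approach opposite the polar C5–O bond and along the C5 methyl group rather than past C6 with its cis C7 chain (polar Felkin–Anh picture), which leads to the 4S, erythro carbinol. The step needs chemoselectivity for C–I over the oxirane, the silyl ether and the two other alkenes, which the weakly basic organochromium provides, and neither enolisation nor epimerisation can occur because C5 carries no hydrogen. Ring closure must outrun intermolecular coupling, which slow addition into high dilution secures, helped by the bends that the cis C9=C10 alkene, the cis oxirane and the geminally disubstituted C1 put into the chain.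

Step 20
Reactants: 26 macrocyclic epoxy alcohol (4S)
Product: 27 C4 3-methylbut-2-enoate of 26
Conditions: 3-methylbut-2-enoyl chloride, pyridine, 4-(dimethylamino)pyridine (0.2 equiv), CH2Cl2, 0 °C to rt
Reagents that add atoms: 3-methylbut-2-enoyl chloride, CC(C)=CC(=O)Cl
Why: Nucleophilic catalysis by the aminopyridine acylates the hindered C4 alcohol at oxygen, so C4 keeps its configuration, and the weak base pyridine limits vinylketene formation and hence loss of conjugation in the acyl group.

Step 21
Reactants: 27 C4 3-methylbut-2-enoate of 26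
Product: 28 target compound CNP0318149.1
Conditions: Bu4NF, AcOH (1:1), THF, 0 °C to rt
Reagents that add atoms: none
Why: Acetic-acid-buffered fluoride removes the primary allylic silyl ether under essentially neutral conditions that the ester, the oxirane and all four stereocentres should survive.

Compound list
1 | geraniol, (2E)-3,7-dimethylocta-2,6-dien-1-ol | CC(C)=CCC/C(C)=C/CO | starting material
2 | [(2S,3S)-3-methyl-3-(4-methylpent-3-en-1-yl)oxiran-2-yl]methanol | CC(C)=CCC[C@]1(C)O[C@H]1CO | intermediate
3 | tert-butyl(dimethyl){[(2S,3S)-3-methyl-3-(4-methylpent-3-en-1-yl)oxiran-2-yl]methoxy}silane | CC(C)=CCC[C@]1(C)O[C@H]1CO[Si](C)(C)C(C)(C)C | intermediate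
4 | (2S)-2-{[(tert-butyldimethylsilyl)oxy]methyl}-2,6-dimethylhept-5-enal | CC(C)=CCC[C@](C)(C=O)CO[Si](C)(C)C(C)(C)C | intermediate
5 | tert-butyl({(2R)-2-[(E)-2-iodoethenyl]-2,6-dimethylhept-5-en-1-yl}oxy)dimethylsilane | CC(C)=CCC[C@](C)(/C=C/I)CO[Si](C)(C)C(C)(C)C | intermediate
6 | (2R)-2-[(E)-2-iodoethenyl]-2,6-dimethylhept-5-en-1-ol | CC(C)=CCC[C@](C)(/C=C/I)CO | intermediate
7 | (2R)-2-[(E)-2-iodoethenyl]-2,6-dimethylhept-5-enal | CC(C)=CCC[C@](C)(/C=C/I)C=O | intermediate
8 | (1E,3S)-1-iodo-3-(2-methoxyethenyl)-3,7-dimethylocta-1,6-diene (E/Z mixture at the enol ether) | CC(C)=CCC[C@](C)(/C=C/I)C=COC | intermediate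
9 | (3S)-3-[(E)-2-iodoethenyl]-3,7-dimethyloct-6-enal | CC(C)=CCC[C@](C)(/C=C/I)CC=O | intermediate
10 | ethyl (triphenyl-λ5-phosphanylidene)acetate | CCOC(=O)C=P(c1ccccc1)(c1ccccc1)c1ccccc1 | starting material
11 | allyl bromide, 3-bromoprop-1-ene | C=CCBr | starting material
12 | (1-ethoxy-1-oxopent-4-en-2-yl)triphenylphosphonium bromide (racemic) | CCOC(=O)C(CC=C)[P+](c1ccccc1)(c1ccccc1)c1ccccc1.[Br-] | intermediate
13 | ethyl 2-(triphenyl-λ5-phosphanylidene)pent-4-enoate | CCOC(=O)C(CC=C)=P(c1ccccc1)(c1ccccc1)c1ccccc1 | intermediate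
14 | ethyl (2E,5S)-5-[(E)-2-iodoethenyl]-5,9-dimethyl-2-(prop-2-en-1-yl)deca-2,8-dienoate | CC(C)=CCC[C@](C)(/C=C/I)C/C=C(\CC=C)C(=O)OCC | intermediate
15 | (2E,5S)-5-[(E)-2-iodoethenyl]-5,9-dimethyl-2-(prop-2-en-1-yl)deca-2,8-dien-1-ol | CC(C)=CCC[C@](C)(/C=C/I)C/C=C(\CC=C)CO | intermediate
16 | tert-butyl({(2E,5S)-5-[(E)-2-iodoethenyl]-5,9-dimethyl-2-(prop-2-en-1-yl)deca-2,8-dien-1-yl}oxy)dimethylsilane | CC(C)=CCC[C@](C)(/C=C/I)C/C=C(\CC=C)CO[Si](C)(C)C(C)(C)C | intermediate
17 | 9-[(4E,7S)-4-{[(tert-butyldimethylsilyl)oxy]methyl}-7-[(E)-2-iodoethenyl]-7,11-dimethyldodeca-4,10-dien-1-yl]-9-borabicyclo[3.3.1]nonane | CC(C)=CCC[C@](C)(/C=C/I)C/C=C(\CCCB1C2CCCC1CCC2)CO[Si](C)(C)C(C)(C)C | intermediate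
18 | (4E,7S)-4-{[(tert-butyldimethylsilyl)oxy]methyl}-7-[(E)-2-iodoethenyl]-7,11-dimethyldodeca-4,10-dien-1-ol | CC(C)=CCC[C@](C)(/C=C/I)C/C=C(\CCCO)CO[Si](C)(C)C(C)(C)C | intermediate
19 | (4E,7S)-4-{[(tert-butyldimethylsilyl)oxy]methyl}-7-[(E)-2-iodoethenyl]-7,11-dimethyldodeca-4,10-dienal | CC(C)=CCC[C@](C)(/C=C/I)C/C=C(\CCC=O)CO[Si](C)(C)C(C)(C)C | intermediate
20 | ethyl (2Z,6E,9S)-6-{[(tert-butyldimethylsilyl)oxy]methyl}-9-[(E)-2-iodoethenyl]-2,9,13-trimethyltetradeca-2,6,12-trienoate | CC(C)=CCC[C@](C)(/C=C/I)C/C=C(\CC/C=C(/C)C(=O)OCC)CO[Si](C)(C)C(C)(C)C | intermediate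
21 | (2Z,6E,9S)-6-{[(tert-butyldimethylsilyl)oxy]methyl}-9-[(E)-2-iodoethenyl]-2,9,13-trimethyltetradeca-2,6,12-trien-1-ol | CC(C)=CCC[C@](C)(/C=C/I)C/C=C(\CC/C=C(/C)CO)CO[Si](C)(C)C(C)(C)C | intermediate
22 | {(2S,3R)-3-[(3E,6S)-3-{[(tert-butyldimethylsilyl)oxy]methyl}-6-[(E)-2-iodoethenyl]-6,10-dimethylundeca-3,9-dien-1-yl]-2-methyloxiran-2-yl}methanol | CC(C)=CCC[C@](C)(/C=C/I)C/C=C(\CC[C@H]1O[C@@]1(C)CO)CO[Si](C)(C)C(C)(C)C | intermediate
23 | (2R,3R)-3-[(3E,6S)-3-{[(tert-butyldimethylsilyl)oxy]methyl}-6-[(E)-2-iodoethenyl]-6,10-dimethylundeca-3,9-dien-1-yl]-2-methyloxirane-2-carbaldehyde (seco iodo epoxy aldehyde) | CC(C)=CCC[C@](C)(/C=C/I)C/C=C(\CC[C@H]1O[C@@]1(C)C=O)CO[Si](C)(C)C(C)(C)C | intermediate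
24 | alkenylchromium dichloride derived from 23 (CrCl2 group in place of iodine at C3, E) | CC(C)=CCC[C@](C)(/C=C/[Cr](Cl)Cl)C/C=C(\CC[C@H]1O[C@@]1(C)C=O)CO[Si](C)(C)C(C)(C)C | intermediate
25 | dichlorochromium alkoxide of 26 (O–CrCl2 at C4) | CC(C)=CCC[C@]1(C)/C=C/[C@H](O[Cr](Cl)Cl)[C@]2(C)O[C@@H]2CC/C(CO[Si](C)(C)C(C)(C)C)=C\C1 | intermediate
26 | (1S,2S,3E,5S,7E,11R)-8-{[(tert-butyldimethylsilyl)oxy]methyl}-1,5-dimethyl-5-(4-methylpent-3-en-1-yl)-12-oxabicyclo[9.1.0]dodeca-3,7-dien-2-ol (ring numbering: 1S,4S,5S,6R) | CC(C)=CCC[C@]1(C)/C=C/[C@H](O)[C@]2(C)O[C@@H]2CC/C(CO[Si](C)(C)C(C)(C)C)=C\C1 | intermediate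
27 | (1R,2S,3E,5S,7E,11R)-8-{[(tert-butyldimethylsilyl)oxy]methyl}-1,5-dimethyl-5-(4-methylpent-3-en-1-yl)-12-oxabicyclo[9.1.0]dodeca-3,7-dien-2-yl 3-methylbut-2-enoate | CC(C)=CCC[C@]1(C)/C=C/[C@H](OC(=O)C=C(C)C)[C@]2(C)O[C@@H]2CC/C(CO[Si](C)(C)C(C)(C)C)=C\C1 | intermediate
28 | (1R,2S,3E,5S,7E,11R)-8-(hydroxymethyl)-1,5-dimethyl-5-(4-methylpent-3-en-1-yl)-12-oxabicyclo[9.1.0]dodeca-3,7-dien-2-yl 3-methylbut-2-enoate (ring numbering: 1S,4S,5R,6R) | CC(C)=CCC[C@]1(C)/C=C/[C@H](OC(=O)C=C(C)C)[C@]2(C)O[C@@H]2CC/C(CO)=C\C1 | target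

Total step count: 21. Longest linear sequence: 20 steps (steps 1–8 and 10–21, from geraniol 1).

Steps most likely to fail

Step 19. Strain in the closing eleven-membered ring may override the open-chain preference at the formyl group, so that facial selectivity at C4 is poor or reversed. A slow closure would also leave time for intermolecular coupling and for chloride opening of the oxirane by Lewis-acidic trivalent chromium. The fallback sets C4 by hydride delivery to a ring ketone instead of by the C–C bond formation. It sets out from 23, which is cyclised as in step 19 without regard to the outcome at C4. The 4R-configured macrocyclic epoxy alcohol F1, alone or mixed with 26, is oxidised with Dess–Martin periodinane to the macrocyclic epoxy enone F2. Zn(BH4)2 in Et2O at low temperature then binds the ketone and oxirane oxygens and should deliver hydride in a 1,2-sense from the flank of the C5 methyl group, away from C6. This gives the erythro alcohol, and the route is rejoined at 26.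

Step 8. The acid needed to hydrolyse the enol ether may also trigger a carbonyl-ene or Prins-type ring closure of the citronellal-like aldehyde onto the trisubstituted alkene, a process favoured by the geminal substitution at C1. The fallback is an acid-free homologation that sets out from 7. Methylenation with Ph3P=CH2 gives (1E,3S)-3-ethenyl-1-iodo-3,7-dimethylocta-1,6-diene F3. 9-Borabicyclo[3.3.1]nonane should add only to the monosubstituted alkene to give the B-alkylborane F4, and alkaline hydrogen peroxide gives (3S)-3-[(E)-2-iodoethenyl]-3,7-dimethyloct-6-en-1-ol F5. Dess–Martin oxidation of F5 rejoins the route at 9.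

Step 20. Acylation of the carbinol between the fully substituted C5 and the ring alkene may be slow. Amine-induced vinylketene formation from the acid chloride would then shift the acyl double bond out of conjugation. The fallback builds the acyl alkene after the ester bond and sets out from 26. Coupling with diethylphosphonoacetic acid (N,N'-dicyclohexylcarbodiimide, catalytic 4-(dimethylamino)pyridine, CH2Cl2), which runs through a reactive phosphonoketene and is little affected by hindrance, gives the C4 (diethoxyphosphoryl)acetate F6. A Horner–Wadsworth–Emmons reaction of F6 with acetone (NaH, THF, 0 °C) installs the C=CMe2 unit directly in conjugation and rejoins the route at 27.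

Further compounds
F1 | step 19 | (1S,2R,3E,5S,7E,11R)-8-{[(tert-butyldimethylsilyl)oxy]methyl}-1,5-dimethyl-5-(4-methylpent-3-en-1-yl)-12-oxabicyclo[9.1.0]dodeca-3,7-dien-2-ol (4R epimer of 26) | CC(C)=CCC[C@]1(C)/C=C/[C@@H](O)[C@]2(C)O[C@@H]2CC/C(CO[Si](C)(C)C(C)(C)C)=C\C1
F2 | step 19 | (1R,3E,5S,7E,11R)-8-{[(tert-butyldimethylsilyl)oxy]methyl}-1,5-dimethyl-5-(4-methylpent-3-en-1-yl)-12-oxabicyclo[9.1.0]dodeca-3,7-dien-2-one | CC(C)=CCC[C@]1(C)/C=C/C(=O)[C@]2(C)O[C@@H]2CC/C(CO[Si](C)(C)C(C)(C)C)=C\C1
F3 | step 8 | (1E,3S)-3-ethenyl-1-iodo-3,7-dimethylocta-1,6-diene | CC(C)=CCC[C@](C)(/C=C/I)C=C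
F4 | step 8 | 9-{(3R)-3-[(E)-2-iodoethenyl]-3,7-dimethyloct-6-en-1-yl}-9-borabicyclo[3.3.1]nonane | CC(C)=CCC[C@](C)(/C=C/I)CCB1C2CCCC1CCC2
F5 | step 8 | (3S)-3-[(E)-2-iodoethenyl]-3,7-dimethyloct-6-en-1-ol | CC(C)=CCC[C@](C)(/C=C/I)CCO
F6 | step 20 | (1R,2S,3E,5S,7E,11R)-8-{[(tert-butyldimethylsilyl)oxy]methyl}-1,5-dimethyl-5-(4-methylpent-3-en-1-yl)-12-oxabicyclo[9.1.0]dodeca-3,7-dien-2-yl (diethoxyphosphoryl)acetate | CC(C)=CCC[C@]1(C)/C=C/[C@H](OC(=O)CP(=O)(OCC)OCC)[C@]2(C)O[C@@H]2CC/C(CO[Si](C)(C)C(C)(C)C)=C\C1
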